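The earlier runs and the new flask were generated by integration on assumed constants, and the scatter is random.

Two questions stand over these flasks: how much target each holds at the end, and what shape that row takes.

| setting | blue | ochre | theta | delta | beta | epsilon |
|---|---|---|---|---|---|---|
| substrate | 0.057 M | 0.057 M | 0.057 M | 0.057 M | 0.057 M | 0.057 M |
| reagent | 0.53 equiv | 5.3 equiv | 1.00 equiv | 2.00 equiv | 4.00 equiv | 8.00 equiv |
| initiator | 1 mol% | 1 mol% | 1 mol% | 1 mol% | 1 mol% | 1 mol% |
| radical scavenger | 0.74 mol% | 0.74 mol% | 0.74 mol% | 0.74 mol% | 0.74 mol% | 0.74 mol% |
| remark | run made earlier | run made earlier |  |  |  |  |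
| time |  |  | 40 min | 40 min | 40 min | 40 min |

| run | time / min | target / % |
|---|---|---|
| blue | 2.50 | 0.8 |
| blue | 5.00 | 29.7 |
| blue | 12.0 | 50.4 |
| blue | 30.0 | 52.7 |
| ochre | 4.00 | 9.3 |
| ochre | 10.0 | 48.5 |
| ochre | 20.0 | 17.9 |
| ochre | 30.0 | 6.1 |

(readings scatter by 1 percentage point)

- amount of target at the end, in percent of the substrate charged for theta, delta, beta, epsilon, in this order
- the shape of the row from first to last (hardly changes / falls, then rises / rises all the way / falls all the way / rises, then falls)

- the numbers in the tables scatter by 1 percentage point (one standard deviation)
- "hardly changes" means that all values lie within two and a half points (for a concentration: within two and a half percent of the largest)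

**First entry.** Each target costs one reagent. Blue shows this: 0.53 equiv of reagent gives a last reading of 52.7% of target.

**Second entry.** Ochre, charged with 5.3 equiv, loses target: 17.9% at 20.0 min, 6.1% at 30.0 min. Read this as reagent plus target giving over-reaction product, at a rate κ[reagent][target], so each lost target costs a second reagent. With the substrate taken as used up, the books read: reagent left equals the charge, minus two, plus target, all in equivalents. Ochre's interval thus averages 3.42 equivalents. Its pseudo-first-order fall of 0.108 /min then reads as κ = 0.0315 /min per equivalent.

**Counting turnovers.** Loss is taken to run for the 35.0 min from the time of blue's mid-rise reading to the end of the new flasks, so κ gives 1.10 as the loss count, κ times the minutes of loss.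

Delta's books make reagent left equal target, so the two fall together and target is one over one plus the count: 47.6%.

In beta, reagent stays 2 equivalents ahead of target. The ratio of target to reagent starts at one part in 3, shrinks by exp(−2n) to 0.0368, and so target is 7.64%. Epsilon, 6 ahead, gives 0.115%.

Theta has different books: its reagent charge equals its substrate, and over-reaction spends part of that reagent, so reagent is the limiting reagent in theta. With theta's rise taken as long as blue's 7.00 min, and reagent and target near 0.5 equivalent each, about 5.51% over-reacts. That takes twice as much from the target ledger, leaving 89.0%.

**The forecast.** It gives 81%, 56%, 14% and 1%, a row that falls all the way: “The row falls throughout.” The shape agrees with this reckoning, but the forecast stands lower on theta and higher on delta, beta and epsilon.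

    initiator → 2 initiating radical (k = 0.00200 /s)
    substrate + initiating radical → capped initiator + first chain carrier (k = 5.10 × 10⁵ /M/s)
    reagent + first chain carrier → target + second chain carrier (k = 56000 /M/s)
    substrate + second chain carrier → by-product + first chain carrier (k = 1.40 × 10⁵ /M/s)
    2 first chain carrier → ended chains A (k = 7.00 × 10⁶ /M/s)
    2 second chain carrier → ended chains B (k = 3.00 × 10⁸ /M/s)
    reagent + target → over-reaction product (k = 0.00990 /M/s)
    first chain carrier + radical scavenger → ended chains C (k = 6.50 × 10⁷ /M/s)

**The flasks.** The row reads 91.3%, 45.1%, 7.20%, 0.205%: it falls all the way. Delta ends with reagent at 46.8% of the substrate charged beside 45.1% of target, the two level. For beta, the loss count 1.10 gave a ratio of 0.0368. Beta holds 7.20% of target beside reagent at 209% of the substrate charged, a ratio of 0.0344.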